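**Retrosynthetic overview**
1. The target is a mixed 1,3-diester of a 2-arylglycerol: the phenol is freed last by hydrogenolysis of a benzyl ether, and before that the (R)-2-methylbutanoate ester is cut (Steglich coupling).
2. (R)-2-Methylbutanoic acid comes from achiral tiglic acid by Ru-catalysed asymmetric hydrogenation (first stereocentre).
3. The isobutyrate ester and the carbinol stereocentre come from a lipase-catalysed desymmetrising mono-acylation of the prochiral 2-arylpropane-1,2,3-triol.
4. The triol comes from an aryllithium (from O-benzylated 2-bromo-5-methylphenol) adding to 2,2-dimethyl-1,3-dioxan-5-one, then acetonide hydrolysis.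
5. Rings: none is formed; the benzene ring is bought, and the dioxane ring of the ketone is bought and only opened.

Assumption: the lipase in step 5 acylates the pro-R hydroxymethyl arm of triol 8 (checked on a first small run by chiral HPLC); if it prefers the other arm, the fallback to step 5 gives the same monoester 10.

**Step 1**
Reactants: 1 tiglic acid [(E)-2-methylbut-2-enoic acid]
Product: 2 (R)-2-methylbutanoic acid
Conditions: H2 (2 atm), Ru(OAc)2[(R)-H8-BINAP] (0.5 mol%), MeOH, 20 °C; distil
Reagents that add atoms: none
Why: Noyori-type asymmetric hydrogenation in which the carboxylate binds ruthenium and H2 is delivered to one face of the trisubstituted alkene, the (R)-ligand giving the (R)-acid (about 97% ee expected from precedent with this ligand, sense confirmed by the negative optical rotation), which sets the first stereocentre from an achiral acid.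

**Step 2**
Reactants: 3 2-bromo-5-methylphenol
Product: 4 2-(benzyloxy)-1-bromo-4-methylbenzene
Conditions: BnBr (1.1 equiv), K2CO3 (1.5 equiv), DMF, 25 °C
Reagents that add atoms: benzyl bromide, BrCc1ccccc1
Why: Williamson ether synthesis, the phenoxide displacing bromide from the benzylic halide, gives an ether that survives organolithium, acid, lipase and carbodiimide steps and is removed under neutral conditions at the end.

**Step 3**
Reactants: 4 2-(benzyloxy)-1-bromo-4-methylbenzene; 5 2,2-dimethyl-1,3-dioxan-5-one
Product: 7 5-[2-(benzyloxy)-4-methylphenyl]-2,2-dimethyl-1,3-dioxan-5-ol, via aryllithium 6 (not isolated)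
Conditions: n-BuLi (1.05 equiv), THF, −78 °C, 30 min; then 5, −78 → −20 °C; sat. aq. NH4Cl
Reagents that add atoms: none
Why: Bromine–lithium exchange at −78 °C is much faster than benzylic deprotonation, and the aryllithium undergoes 1,2-addition to the activated dialkoxy ketone to give the achiral tertiary alcohol with both CH2O arms already in place.

**Step 4**
Reactants: 7 5-[2-(benzyloxy)-4-methylphenyl]-2,2-dimethyl-1,3-dioxan-5-ol
Product: 8 2-[2-(benzyloxy)-4-methylphenyl]propane-1,2,3-triol
Conditions: AcOH/H2O (4:1), 40 °C
Reagents that add atoms: none
Why: Acid-catalysed acetal hydrolysis releases the two primary hydroxyls, while the tertiary benzylic alcohol does not ionise because the cation would be flanked by two oxygen-bearing carbons.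

**Step 5**
Reactants: 8 2-[2-(benzyloxy)-4-methylphenyl]propane-1,2,3-triol; 9 isobutyric anhydride (2-methylpropanoic anhydride)
Product: 10 (2R)-2-[2-(benzyloxy)-4-methylphenyl]-2,3-dihydroxypropyl 2-methylpropanoate
Conditions: immobilized Burkholderia cepacia lipase (Amano PS-IM), 9 (1.2 equiv), t-BuOMe, 25 °C; filter, cold aq. NaHCO3 wash, use crude below 30 °C
Reagents that add atoms: none
Why: Lipase-catalysed enantiotopic-group-selective acylation (enzymatic desymmetrization) in which the serine hydrolase transfers the isobutyryl group to only one of the two primary CH2OH arms and leaves the tertiary OH alone, which sets the carbinol centre as R, and the slower second acylation of the minor enantiomer to the diester raises the ee further.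

**Step 6**
Reactants: 10 (2R)-2-[2-(benzyloxy)-4-methylphenyl]-2,3-dihydroxypropyl 2-methylpropanoate; 2 (R)-2-methylbutanoic acid
Product: 11 (2S)-2-[2-(benzyloxy)-4-methylphenyl]-2-hydroxy-3-[(2-methylpropanoyl)oxy]propyl (2R)-2-methylbutanoate
Conditions: DCC (1.2 equiv), DMAP (0.1 equiv), CH2Cl2, 0 °C
Reagents that add atoms: none
Why: Steglich esterification acylates the primary hydroxyl only (the tertiary one is too hindered) at 0 °C, fast enough to outrun acyl migration and without epimerising the α-centre of the acid; the carbinol descriptor changes from R to S only because the CIP priorities of the two arms swap.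

**Step 7**
Reactants: 11 (2S)-2-[2-(benzyloxy)-4-methylphenyl]-2-hydroxy-3-[(2-methylpropanoyl)oxy]propyl (2R)-2-methylbutanoate
Product: 12 (2S)-2-hydroxy-2-(2-hydroxy-4-methylphenyl)-3-[(2-methylpropanoyl)oxy]propyl (2R)-2-methylbutanoate
Conditions: H2 (1 atm), 10% Pd/C, EtOAc, 25 °C
Reagents that add atoms: none
Why: Catalytic hydrogenolysis cleaves the benzyl aryl ether under neutral conditions that leave both esters, both stereocentres and the hindered, electron-poor tertiary benzylic alcohol untouched.

**Compound list**
1 | tiglic acid, (E)-2-methylbut-2-enoic acid | C/C=C(\C)C(=O)O | starting material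
2 | (R)-2-methylbutanoic acid | CC[C@@H](C)C(=O)O | intermediate
3 | 2-bromo-5-methylphenol | Cc1ccc(Br)c(O)c1 | starting material
4 | 2-(benzyloxy)-1-bromo-4-methylbenzene | Cc1ccc(Br)c(OCc2ccccc2)c1 | intermediate
5 | 2,2-dimethyl-1,3-dioxan-5-one | CC1(C)OCC(=O)CO1 | starting material
6 | [2-(benzyloxy)-4-methylphenyl]lithium (aryllithium) | [Li]c1ccc(C)cc1OCc1ccccc1 | intermediate
7 | 5-[2-(benzyloxy)-4-methylphenyl]-2,2-dimethyl-1,3-dioxan-5-ol | CC1(C)OCC(O)(CO1)c1ccc(C)cc1OCc1ccccc1 | intermediate
8 | 2-[2-(benzyloxy)-4-methylphenyl]propane-1,2,3-triol | OCC(O)(CO)c1ccc(C)cc1OCc1ccccc1 | intermediate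
9 | isobutyric anhydride (2-methylpropanoic anhydride) | CC(C)C(=O)OC(=O)C(C)C | starting material
10 | (2R)-2-[2-(benzyloxy)-4-methylphenyl]-2,3-dihydroxypropyl 2-methylpropanoate | OC[C@@](O)(COC(=O)C(C)C)c1ccc(C)cc1OCc1ccccc1 | intermediate
11 | (2S)-2-[2-(benzyloxy)-4-methylphenyl]-2-hydroxy-3-[(2-methylpropanoyl)oxy]propyl (2R)-2-methylbutanoate | CC[C@@H](C)C(=O)OC[C@@](O)(COC(=O)C(C)C)c1ccc(C)cc1OCc1ccccc1 | intermediate
12 | (2S)-2-hydroxy-2-(2-hydroxy-4-methylphenyl)-3-[(2-methylpropanoyl)oxy]propyl (2R)-2-methylbutanoate | CC[C@@H](C)C(=O)OC[C@@](O)(COC(=O)C(C)C)c1ccc(C)cc1O | target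

**Step count and risks**
Total steps: 7. Longest linear sequence: 6 steps (steps 2 to 7, from 2-bromo-5-methylphenol); step 1 is a one-step side branch that joins at step 6.

The three steps most likely to fail:

Step 5 (enzymatic desymmetrization). The reacting CH2OH groups sit next to a crowded quaternary carbinol carrying an ortho-substituted aryl group, so the rate, the ee and even the sense of the lipase are uncertain. The fallback sets out from triol 8 and comes back at monoester 10. The triol is acylated on both primary hydroxyls with isobutyryl chloride (2.2 equiv, pyridine, CH2Cl2, 0 °C) to give the achiral diester 2-[2-(benzyloxy)-4-methylphenyl]-2-hydroxypropane-1,3-diyl bis(2-methylpropanoate) F1. The same lipase is then run in the hydrolytic direction (pH 7 phosphate buffer/t-BuOMe, 25 °C, pH-stat) to cleave one enantiotopic ester. A lipase recognises the same arm in both directions, so hydrolysis gives the mirror-image monoester of the acylation mode; whichever sense the enzyme shows, one of the two modes delivers (R)-10.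

Step 6 (second esterification). Under DMAP the free monoester 10 can shift its isobutyryl group to the other primary oxygen, which racemises the carbinol centre, and the activated chiral acid could epimerise. The fallback sets out from acid 2 and monoester 10 and comes back at diester 11. Acid 2 is converted with oxalyl chloride and catalytic DMF (CH2Cl2, 0 → 20 °C) into (2R)-2-methylbutanoyl chloride F2, which is distilled and added to 10 in CH2Cl2/pyridine at −20 °C with no nucleophilic catalyst. The isolated acyl chloride reacts with the primary hydroxyl within minutes under weak-base conditions, which leaves less time and less basicity for acyl migration.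

Step 3 (aryllithium addition). Ketone 5 is enolisable, so proton transfer can compete with addition and lower the yield. The fallback sets out from bromide 4 and comes back at triol 8, bypassing 7 and step 4. Aryllithium 6, made as before, is added at −78 °C in THF to the non-enolisable diethyl 2-oxopropanedioate (CCOC(=O)C(=O)C(=O)OCC) to give diethyl 2-[2-(benzyloxy)-4-methylphenyl]-2-hydroxypropanedioate F3. LiAlH4 (THF, 0 °C) then reduces both ester groups to give triol 8 directly.

**Further compounds**
F1 | step 5 | 2-[2-(benzyloxy)-4-methylphenyl]-2-hydroxypropane-1,3-diyl bis(2-methylpropanoate) | CC(C)C(=O)OCC(O)(COC(=O)C(C)C)c1ccc(C)cc1OCc1ccccc1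
F2 | step 6 | (2R)-2-methylbutanoyl chloride | CC[C@@H](C)C(=O)Cl
F3 | step 3 | diethyl 2-[2-(benzyloxy)-4-methylphenyl]-2-hydroxypropanedioate | CCOC(=O)C(O)(C(=O)OCC)c1ccc(C)cc1OCc1ccccc1
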